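The route rests on disconnecting the bond between C5, the benzylic methine of the saturated ring, and the first CH2 of the 5-phenylpentyl chain. A nickel/Pybox-catalysed enantioconvergent Negishi coupling joins racemic 5-chloro-3,4-dimethoxy-2-methyl-5,6,7,8-tetrahydroquinoline with (5-phenylpentyl)zinc bromide, forming this C(sp3)–C(sp3) bond and the (5R) centre in one operation. The step exploits C5 being attached to C4a of the pyridine ring within the fused six-membered carbocycle: its C–Cl bond gives a planar, ring-stabilised radical that the chiral catalyst captures on one face. The chloride comes from a 5-ketone built by intramolecular Minisci closure of the carbocycle; the N-oxide is installed last.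

Key step: step 9

Assumption: the facial sense of the nickel/Pybox catalyst at C5 is assigned by analogy with 1-haloindanes and the (R,R)-ligand is written for the (5R) product; if a pilot run shows the opposite sense, the equally available (S,S)-ligand is used with no other change.

Step 1
Reactants: 1 3-methoxy-2-methylpyridin-4(1H)-one
Product: 2 5-iodo-3-methoxy-2-methylpyridin-4(1H)-one
Conditions: NIS (1.1 equiv), DMF, rt
Reagents that add atoms: N-iodosuccinimide, O=C1CCC(=O)N1I
Why: Electrophilic aromatic iodination of the enaminone-like 4-pyridone, whose only free nucleophilic carbon is C5 because C3 carries the methoxy group and C6 is the electrophilic beta-carbon.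

Step 2
Reactants: 2 5-iodo-3-methoxy-2-methylpyridin-4(1H)-one
Product: 3 4-chloro-5-iodo-3-methoxy-2-methylpyridine
Conditions: POCl3 (neat), 100 °C; then ice, aq. NaOH to pH 9
Reagents that add atoms: phosphoryl chloride, O=P(Cl)(Cl)Cl
Why: Deoxychlorination of a 4-pyridone with POCl3, the standard entry to 4-chloropyridines, which leaves the iodide at the unactivated beta-position untouched.

Step 3
Reactants: 3 4-chloro-5-iodo-3-methoxy-2-methylpyridine
Product: 4 5-iodo-3,4-dimethoxy-2-methylpyridine
Conditions: NaOMe (3 equiv), MeOH, 90 °C (sealed tube)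
Reagents that add atoms: sodium methoxide, [Na+].[O-]C
Why: Nucleophilic aromatic substitution (SNAr) at the 4-position, which is activated by the ring nitrogen, whereas the 5-iodide cannot react by this pathway without copper.

Step 4
Reactants: 4 5-iodo-3,4-dimethoxy-2-methylpyridine; 5 glutaric anhydride
Product: 7 5-(4,5-dimethoxy-6-methylpyridin-3-yl)-5-oxopentanoic acid, via pyridylmagnesium chloride 6 (not isolated)
Conditions: iPrMgCl·LiCl (1.1 equiv), THF, –20 °C; then cannulated into 5 (1.5 equiv), THF, –78 °C to rt; aq. HCl to pH 4
Reagents that add atoms: none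
Why: Iodine–magnesium exchange with iPrMgCl·LiCl gives the 3-pyridyl Grignard reagent, which opens the cyclic anhydride by acylation, the carboxylate released on ring opening holding back a second addition.

Step 5
Reactants: 7 5-(4,5-dimethoxy-6-methylpyridin-3-yl)-5-oxopentanoic acid
Product: 8 3,4-dimethoxy-2-methyl-7,8-dihydroquinolin-5(6H)-one
Conditions: AgNO3 (20 mol %), (NH4)2S2O8 (2.5 equiv), TFA (1.5 equiv), MeCN/H2O 1:1, 0.02 M, 70 °C
Reagents that add atoms: none
Why: Intramolecular decarboxylative Minisci reaction, in which divalent silver generated by persulfate oxidises the carboxylate, the primary alkyl radical left after loss of CO2 attacks the only free ring carbon (the alpha-position of the protonated pyridine, ortho to the acyl group) in a six-membered closure of the aryl-ketone-to-tetralone type, and oxidation restores aromaticity.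

Step 6
Reactants: 8 3,4-dimethoxy-2-methyl-7,8-dihydroquinolin-5(6H)-one
Product: 9 rac-3,4-dimethoxy-2-methyl-5,6,7,8-tetrahydroquinolin-5-ol
Conditions: NaBH4 (1 equiv), MeOH, 0 °C
Reagents that add atoms: none
Why: Borohydride reduction of the aryl ketone, where no stereocontrol is wanted because the racemic alcohol feeds a stereoconvergent coupling.

Step 7
Reactants: 9 rac-3,4-dimethoxy-2-methyl-5,6,7,8-tetrahydroquinolin-5-ol
Product: 10 rac-5-chloro-3,4-dimethoxy-2-methyl-5,6,7,8-tetrahydroquinoline
Conditions: SOCl2 (1.5 equiv), CH2Cl2, 0 °C; cold aq. NaHCO3; used at once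
Reagents that add atoms: thionyl chloride, O=S(Cl)Cl
Why: Deoxychlorination of the secondary pyridylic alcohol with thionyl chloride, in which protonation of the ring nitrogen by the HCl formed tempers ionisation until the cold basic work-up.

Step 8
Reactants: 11 (5-bromopentyl)benzene
Product: 12 (5-phenylpentyl)zinc bromide
Conditions: Zn dust (1.5 equiv), I2 (5 mol %), DMA, 70 °C; titrated solution
Reagents that add atoms: zinc, [Zn]
Why: Direct insertion of iodine-activated zinc into the primary C–Br bond in a polar amide solvent, which gives the alkylzinc bromide as a solution that is used as such.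

Step 9
Reactants: 10 rac-5-chloro-3,4-dimethoxy-2-methyl-5,6,7,8-tetrahydroquinoline; 12 (5-phenylpentyl)zinc bromide
Product: 13 (5R)-3,4-dimethoxy-2-methyl-5-(5-phenylpentyl)-5,6,7,8-tetrahydroquinoline
Conditions: NiBr2·diglyme (10 mol %), (R,R)-iPr-Pybox [2,6-bis((4R)-4-isopropyl-4,5-dihydrooxazol-2-yl)pyridine] (13 mol %), 12 (1.6 equiv), DMA, 0 °C, 24 h
Reagents that add atoms: none
Why: This is a nickel-catalysed enantioconvergent Negishi alkyl–alkyl coupling of a racemic secondary benzylic halide, the closest known type being the NiBr2·diglyme/Pybox coupling of 1-haloindanes with primary alkylzinc halides. A monovalent nickel–alkyl species formed by transmetalation abstracts chlorine from either enantiomer of 10 to give the same planar C5 radical, stabilised by the pyridine ring through C4a; the chiral (Pybox)nickel alkyl captures this radical and the trivalent nickel intermediate reductively eliminates the C5–CH2 bond. No ring is closed. The C5 stereocentre is controlled by the C2-symmetric ligand, which distinguishes the two faces of the ring-held radical (flanked by the C4a/C4-methoxy side and the C6 methylene) in the capture and reductive elimination events, so both enantiomers of 10 should converge on (5R). The step needs cross-coupling to outrun beta-hydride elimination to the 7,8-dihydroquinoline and must avoid catalyst poisoning by nitrogen. The tridentate ligand leaves no open site for beta-hydride elimination, and the ring nitrogen is shielded by the 2-methyl group and C8 and is kept unoxidised until the last step.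

Step 10
Reactants: 13 (5R)-3,4-dimethoxy-2-methyl-5-(5-phenylpentyl)-5,6,7,8-tetrahydroquinoline
Product: 14 (5R)-3,4-dimethoxy-2-methyl-5-(5-phenylpentyl)-5,6,7,8-tetrahydroquinoline 1-oxide
Conditions: mCPBA (1.2 equiv), CH2Cl2, 0 °C to rt; aq. K2CO3 wash
Reagents that add atoms: 3-chloroperoxybenzoic acid, O=C(OO)c1cccc(Cl)c1
Why: N-oxidation of the pyridine nitrogen, the only nucleophilic site, by the peracid, which does not touch the non-acidic C5–H stereocentre.

Compound list
1 | 3-methoxy-2-methylpyridin-4(1H)-one | COc1c(C)[nH]ccc1=O | starting material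
2 | 5-iodo-3-methoxy-2-methylpyridin-4(1H)-one | COc1c(C)[nH]cc(I)c1=O | intermediate
3 | 4-chloro-5-iodo-3-methoxy-2-methylpyridine | COc1c(C)ncc(I)c1Cl | intermediate
4 | 5-iodo-3,4-dimethoxy-2-methylpyridine | COc1c(C)ncc(I)c1OC | intermediate
5 | glutaric anhydride | O=C1CCCC(=O)O1 | starting material
6 | (4,5-dimethoxy-6-methylpyridin-3-yl)magnesium chloride, LiCl complex, not isolated | COc1c(C)ncc([Mg]Cl)c1OC | intermediate
7 | 5-(4,5-dimethoxy-6-methylpyridin-3-yl)-5-oxopentanoic acid | COc1c(C)ncc(C(=O)CCCC(=O)O)c1OC | intermediate
8 | 3,4-dimethoxy-2-methyl-7,8-dihydroquinolin-5(6H)-one | COc1c(OC)c(C)nc2c1C(=O)CCC2 | intermediate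
9 | rac-3,4-dimethoxy-2-methyl-5,6,7,8-tetrahydroquinolin-5-ol | COc1c(OC)c(C)nc2c1C(O)CCC2 | intermediate
10 | rac-5-chloro-3,4-dimethoxy-2-methyl-5,6,7,8-tetrahydroquinoline | COc1c(OC)c(C)nc2c1C(Cl)CCC2 | intermediate
11 | (5-bromopentyl)benzene | BrCCCCCc1ccccc1 | starting material
12 | (5-phenylpentyl)zinc bromide | Br[Zn]CCCCCc1ccccc1 | intermediate
13 | (5R)-3,4-dimethoxy-2-methyl-5-(5-phenylpentyl)-5,6,7,8-tetrahydroquinoline | COc1c(OC)c(C)nc2c1[C@H](CCCCCc1ccccc1)CCC2 | intermediate
14 | (5R)-3,4-dimethoxy-2-methyl-5-(5-phenylpentyl)-5,6,7,8-tetrahydroquinoline 1-oxide | COc1c(OC)c(C)[n+]([O-])c2c1[C@H](CCCCCc1ccccc1)CCC2 | target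

Total step count: 10. Longest linear sequence: 9 (steps 1 to 7, 9 and 10; step 8 is a one-step side branch).

Steps most likely to fail

Step 9. The enantioselectivity may erode on this six-membered pyridylic halide flanked by the C4 methoxy group, or 10 may be lost by beta-hydride elimination or ionisation to the 7,8-dihydroquinoline before coupling. The fallback sets out from ketone 8 and bromide 11 and comes back at 13. Bromide 11 is converted with Mg in THF into (5-phenylpentyl)magnesium bromide F1, which is added to 8 (CeCl3, THF, –78 °C) to give the tertiary alcohol rac-3,4-dimethoxy-2-methyl-5-(5-phenylpentyl)-5,6,7,8-tetrahydroquinolin-5-ol F2. Dehydration (p-TsOH, toluene, reflux) should give the endocyclic alkene 3,4-dimethoxy-2-methyl-5-(5-phenylpentyl)-7,8-dihydroquinoline F3. Iridium-catalysed asymmetric hydrogenation ([Ir(cod)(tBu-PHOX)]BArF, the ligand antipode chosen for 5R, H2 50 bar, CH2Cl2) then sets C5 by face-selective hydrogen delivery and gives 13.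

Step 5. Closure of the six-membered ring by the primary radical may be slow, so that hydrogen abstraction, intermolecular addition or over-oxidation of the electron-rich ring competes. The fallback replaces the radical closure at C8a by polar chemistry; it sets out from iodide 4 and comes back at alcohol 9, bypassing 7 and 8. Activation of 4 with phenyl chloroformate (THF, –40 °C) and addition of commercial but-3-enylmagnesium bromide at the free alpha-carbon should give phenyl 2-(but-3-en-1-yl)-3-iodo-4,5-dimethoxy-6-methylpyridine-1(2H)-carboxylate F4. This is aromatised without isolation (o-chloranil, toluene, reflux; aq. NaOH work-up) to 2-(but-3-en-1-yl)-3-iodo-4,5-dimethoxy-6-methylpyridine F5. Hydroboration–oxidation (9-BBN, THF; NaBO3) gives 4-(3-iodo-4,5-dimethoxy-6-methylpyridin-2-yl)butan-1-ol F6, and oxidation with Dess–Martin periodinane gives 4-(3-iodo-4,5-dimethoxy-6-methylpyridin-2-yl)butanal F7. An intramolecular Nozaki–Hiyama–Kishi reaction (CrCl2, NiCl2 cat., DMF) closes the ring at C5 and gives 9.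

Step 4. The iodine–magnesium exchange may be incomplete on the electron-rich ring, the Grignard reagent may add twice at the anhydride, and the amphoteric keto acid may be lost on isolation. The fallback sets out from 4 and comes back at 7. A palladium-catalysed carbonylative Negishi coupling of 4 with commercial (4-ethoxy-4-oxobutyl)zinc bromide (Pd(PPh3)4, CO 1 atm, THF, 50 °C) should give ethyl 5-(4,5-dimethoxy-6-methylpyridin-3-yl)-5-oxopentanoate F8, and saponification (LiOH, THF/H2O; then pH 4) gives 7.

Further compounds
F1 | step 9 | (5-phenylpentyl)magnesium bromide | Br[Mg]CCCCCc1ccccc1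
F2 | step 9 | rac-3,4-dimethoxy-2-methyl-5-(5-phenylpentyl)-5,6,7,8-tetrahydroquinolin-5-ol | COc1c(OC)c(C)nc2c1C(O)(CCCCCc1ccccc1)CCC2
F3 | step 9 | 3,4-dimethoxy-2-methyl-5-(5-phenylpentyl)-7,8-dihydroquinoline | COc1c(OC)c(C)nc2c1C(CCCCCc1ccccc1)=CCC2
F4 | step 5 | phenyl 2-(but-3-en-1-yl)-3-iodo-4,5-dimethoxy-6-methylpyridine-1(2H)-carboxylate | COC1=C(C)N(C(=O)Oc2ccccc2)C(CCC=C)C(I)=C1OC
F5 | step 5 | 2-(but-3-en-1-yl)-3-iodo-4,5-dimethoxy-6-methylpyridine | COc1c(C)nc(CCC=C)c(I)c1OC
F6 | step 5 | 4-(3-iodo-4,5-dimethoxy-6-methylpyridin-2-yl)butan-1-ol | COc1c(C)nc(CCCCO)c(I)c1OC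
F7 | step 5 | 4-(3-iodo-4,5-dimethoxy-6-methylpyridin-2-yl)butanal | COc1c(C)nc(CCCC=O)c(I)c1OC
F8 | step 4 | ethyl 5-(4,5-dimethoxy-6-methylpyridin-3-yl)-5-oxopentanoate | CCOC(=O)CCCC(=O)c1cnc(C)c(OC)c1OC
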